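The benzo ring of the 2,3-dihydrobenzofuran (C3a, C4, C5, C6, C7, C7a) carries oxygen at C7a, C7 and C6, hydrogen at C5 and carbon at C4 and C3a. The route cuts it into a squarate-derived dialkoxycyclobutenone (C7a, C7, C6, C5) and one alkene (C4, C3a). Heating the 4-alkenylcyclobutenone opens the four-membered ring to a dienylketene that closes by 6π electrocyclisation (new bond C3a–C7a) and enolises, giving the fully substituted arene with the C7a hydroxyl free for the later O1–C2 closure. The precursor is an α-(oxocyclobutenyl)acrylate whose γ- and δ-carbons (future C3 and C2) already carry both aryl groups from an auxiliary-controlled aldol reaction.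

Key step: step 12

Assumption: 2-[3,5-bis(benzyloxy)phenyl]acetic acid, 3,4,5-tris(benzyloxy)benzaldehyde, 3,5-bis(benzyloxy)benzyl bromide and diisopropyl squarate are taken as catalogue compounds.

Remark on protecting groups: benzyl ethers (aryl OH) and isopropyl ethers (squarate oxygens) are used so that all nine ethers fall to BCl3 at low temperature. A BBr3 demethylation would expose the stilbene and the 2-aryl-dihydrobenzofuran to strong acid. The isopropyl groups should also make the 4-chlorocyclobutenone less prone to dealkylation.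

Remark on stereochemistry: only the arylmethine carbon (future C3) must be correct in the precursor. The silyloxy carbon (future C2) is carried syn to it, so that ring closure gives the 2,3-trans ring whether it runs through the benzylic cation or by displacement with inversion.

Step 1
Reactants: 1 2-[3,5-bis(benzyloxy)phenyl]acetic acid; 2 (R)-4-benzyloxazolidin-2-one
Product: 4 (R)-4-benzyl-3-{2-[3,5-bis(benzyloxy)phenyl]acetyl}oxazolidin-2-one, via mixed pivalic anhydride 3 (not isolated)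
Conditions: PivCl, Et3N, THF, −20 °C; then LiCl, 2, −20 °C → rt
Reagents that add atoms: none
Why: Mixed-anhydride N-acylation of the oxazolidinone (LiCl/Et3N variant), in which the hindered pivaloyl carbonyl of 3 directs attack to the arylacetyl carbonyl; no stereocentre is formed.

Step 2
Reactants: 4 (R)-4-benzyl-3-{2-[3,5-bis(benzyloxy)phenyl]acetyl}oxazolidin-2-one; 5 3,4,5-tris(benzyloxy)benzaldehyde
Product: 7 (R)-4-benzyl-3-{(2R,3R)-2-[3,5-bis(benzyloxy)phenyl]-3-hydroxy-3-[3,4,5-tris(benzyloxy)phenyl]propanoyl}oxazolidin-2-one, via dibutylboron (Z)-enolate 6 (not isolated)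
Conditions: Bu2BOTf, iPr2NEt, CH2Cl2, −78 → 0 °C; 5, −78 → 0 °C; then pH 7 buffer, MeOH, 30% H2O2, 0 °C
Reagents that add atoms: none
Why: Evans syn-aldol reaction: the (Z)-boron enolate adds to the aldehyde through a chair-like Zimmerman–Traxler transition state on the enolate face remote from the benzyl group of the auxiliary, which sets the arylmethine carbon (future C3) as R and the carbinol carbon syn to it as R.

Step 3
Reactants: 7 (R)-4-benzyl-3-{(2R,3R)-2-[3,5-bis(benzyloxy)phenyl]-3-hydroxy-3-[3,4,5-tris(benzyloxy)phenyl]propanoyl}oxazolidin-2-one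
Product: 8 (R)-4-benzyl-3-{(2R,3R)-2-[3,5-bis(benzyloxy)phenyl]-3-(tert-butyldimethylsilyloxy)-3-[3,4,5-tris(benzyloxy)phenyl]propanoyl}oxazolidin-2-one
Conditions: TBSOTf, 2,6-lutidine, CH2Cl2, 0 °C
Reagents that add atoms: tert-butyldimethylsilyl triflate, CC(C)(C)[Si](C)(C)OS(=O)(=O)C(F)(F)F
Why: Silylation of the hindered secondary benzylic alcohol with the silyl triflate, which also blocks retro-aldol cleavage later; no stereocentre is affected.

Step 4
Reactants: 8 (R)-4-benzyl-3-{(2R,3R)-2-[3,5-bis(benzyloxy)phenyl]-3-(tert-butyldimethylsilyloxy)-3-[3,4,5-tris(benzyloxy)phenyl]propanoyl}oxazolidin-2-one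
Product: 9 (2S,3R)-2-[3,5-bis(benzyloxy)phenyl]-3-(tert-butyldimethylsilyloxy)-3-[3,4,5-tris(benzyloxy)phenyl]propan-1-ol
Conditions: LiBH4, H2O (1 equiv), Et2O, 0 °C
Reagents that add atoms: none
Why: Reductive removal of the auxiliary (borohydride reduction of the exocyclic imide carbonyl), which frees the primary alcohol without touching the two stereocentres and returns the oxazolidinone.

Step 5
Reactants: 9 (2S,3R)-2-[3,5-bis(benzyloxy)phenyl]-3-(tert-butyldimethylsilyloxy)-3-[3,4,5-tris(benzyloxy)phenyl]propan-1-ol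
Product: 10 (2R,3R)-2-[3,5-bis(benzyloxy)phenyl]-3-(tert-butyldimethylsilyloxy)-3-[3,4,5-tris(benzyloxy)phenyl]propanal
Conditions: DMP, CH2Cl2, 0 °C → rt
Reagents that add atoms: none
Why: Dess–Martin oxidation under neutral, non-basic conditions, chosen so that the α-aryl aldehyde is not enolised; 10 should be used at once without chromatography.

Step 6
Reactants: 10 (2R,3R)-2-[3,5-bis(benzyloxy)phenyl]-3-(tert-butyldimethylsilyloxy)-3-[3,4,5-tris(benzyloxy)phenyl]propanal
Product: 11 (3R,4R)-3-[3,5-bis(benzyloxy)phenyl]-1,1-dibromo-4-(tert-butyldimethylsilyloxy)-4-[3,4,5-tris(benzyloxy)phenyl]but-1-ene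
Conditions: PPh3, CBr4, Zn, CH2Cl2, rt; then 10, 0 °C
Reagents that add atoms: carbon tetrabromide, BrC(Br)(Br)Br
Why: First stage of the Corey–Fuchs homologation (Wittig-type dibromo-olefination with the preformed, base-free dibromomethylene ylide), which adds the future C4 without exposing the enolisable arylmethine centre to amine or alkoxide.

Step 7
Reactants: 11 (3R,4R)-3-[3,5-bis(benzyloxy)phenyl]-1,1-dibromo-4-(tert-butyldimethylsilyloxy)-4-[3,4,5-tris(benzyloxy)phenyl]but-1-ene
Product: 13 methyl (4S,5R)-4-[3,5-bis(benzyloxy)phenyl]-5-(tert-butyldimethylsilyloxy)-5-[3,4,5-tris(benzyloxy)phenyl]pent-2-ynoate, via lithium acetylide 12 (not isolated)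
Conditions: n-BuLi (2.05 equiv), THF, −78 °C; then ClCO2Me, −78 °C
Reagents that add atoms: methyl chloroformate, COC(=O)Cl
Why: Second stage of the Corey–Fuchs sequence (bromine–lithium exchange and Fritsch–Buttenberg–Wiechell rearrangement to the lithium acetylide) followed by C-acylation with the chloroformate; at −78 °C with two equivalents of base the acetylide should form faster than the propargylic arylmethine proton is removed, so the stereocentre is kept.

Step 8
Reactants: 13 methyl (4S,5R)-4-[3,5-bis(benzyloxy)phenyl]-5-(tert-butyldimethylsilyloxy)-5-[3,4,5-tris(benzyloxy)phenyl]pent-2-ynoate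
Product: 14 methyl (2E,4R,5R)-4-[3,5-bis(benzyloxy)phenyl]-5-(tert-butyldimethylsilyloxy)-2-(tributylstannyl)-5-[3,4,5-tris(benzyloxy)phenyl]pent-2-enoate
Conditions: Bu3SnH, Pd(PPh3)4 (3 mol %), THF, 0 °C → rt
Reagents that add atoms: tributyltin hydride, CCCC[SnH](CCCC)CCCC
Why: Palladium-catalysed syn-hydrostannation of an alkynoate, which places tin on the carbon next to the ester and hydrogen on the distal carbon, cis to each other, so that the side chain ends up trans to tin.

Step 9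
Reactants: 15 diisopropyl squarate (3,4-diisopropoxycyclobut-3-ene-1,2-dione)
Product: 16 4-hydroxy-2,3-diisopropoxycyclobut-2-en-1-one (racemic)
Conditions: LiAlH(OtBu)3, THF, −78 → 0 °C
Reagents that add atoms: none
Why: Mono-reduction by the hindered alkoxyaluminium hydride (1,2-hydride addition to one of the two equivalent squarate carbonyls), a known entry to 4-hydroxy-2,3-dialkoxycyclobutenones; the new carbinol centre is racemic and without consequence.

Step 10
Reactants: 16 4-hydroxy-2,3-diisopropoxycyclobut-2-en-1-one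
Product: 17 4-chloro-2,3-diisopropoxycyclobut-2-en-1-one (racemic)
Conditions: PPh3, NCS, CH2Cl2, −20 → 0 °C
Reagents that add atoms: N-chlorosuccinimide, O=C1CCC(=O)N1Cl
Why: Appel-type deoxychlorination through the alkoxyphosphonium salt under neutral conditions, which avoids the acid-promoted collapse of 16 to the semisquarate; 17 is racemic and should be used crude with exclusion of moisture.

Step 11
Reactants: 14 methyl (2E,4R,5R)-4-[3,5-bis(benzyloxy)phenyl]-5-(tert-butyldimethylsilyloxy)-2-(tributylstannyl)-5-[3,4,5-tris(benzyloxy)phenyl]pent-2-enoate; 17 4-chloro-2,3-diisopropoxycyclobut-2-en-1-one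
Product: 18 methyl (2Z,4R,5R)-4-[3,5-bis(benzyloxy)phenyl]-5-(tert-butyldimethylsilyloxy)-2-(2,3-diisopropoxy-4-oxocyclobut-2-en-1-yl)-5-[3,4,5-tris(benzyloxy)phenyl]pent-2-enoate (both epimers at the ring carbon)
Conditions: Pd2(dba)3 (2.5 mol %), P(2-furyl)3 (10 mol %), CuI (10 mol %), THF/NMP, 35–40 °C
Reagents that add atoms: none
Why: Stille cross-coupling of an allylic-type chloride: zerovalent palladium ionises the C–Cl bond of 17, the alkenyl group of 14 is transferred from tin with retention of geometry (CuI assisting) and reductive elimination at the former C–Cl carbon restores the conjugated enone; the new ring stereocentre forms unselectively and is erased in step 12, and the temperature stays below that of ring opening.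

Step 12
Reactants: 18 methyl (2Z,4R,5R)-4-[3,5-bis(benzyloxy)phenyl]-5-(tert-butyldimethylsilyloxy)-2-(2,3-diisopropoxy-4-oxocyclobut-2-en-1-yl)-5-[3,4,5-tris(benzyloxy)phenyl]pent-2-enoate
Product: 21 methyl 2-{(1S,2R)-1-[3,5-bis(benzyloxy)phenyl]-2-(tert-butyldimethylsilyloxy)-2-[3,4,5-tris(benzyloxy)phenyl]ethyl}-3-hydroxy-4,5-diisopropoxybenzoate, via dienylketene 19 (not isolated), via cyclohexa-2,4-dienone 20 (not isolated)
Conditions: toluene (degassed, 0.02 M), 100 °C
Reagents that add atoms: none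
Why: On heating, the cyclobutenone should open by thermal conrotatory 4π electrocyclic cleavage of its C(=O)–CH ring bond to the dienylketene 19; only the rotamer with the acrylate arm turned inward can react further, and because outward opening is reversible all material should drain through it. Disrotatory 6π electrocyclisation of 19 joins the ketene carbon to the alkene terminus (C7a–C3a) and closes the six-membered carbocycle as dienone 20, whose enolisation gives phenol 21; this is the known thermal benzannulation of 4-alkenylcyclobutenones (the hydrogen-substituted counterpart of the Moore rearrangement and the second half of the Danheiser benzannulation). No stereocentre is created: both ring-carbon epimers of 18 converge on one ketene and the transient sp3 centre at C3a of 20 is erased on aromatisation. Regiochemistry needs no control, since connectivity alone places OH at C7a, the isopropoxy groups at C7 and C6, H at C5, the ester at C4 and the side chain at C3a. The selectivity that matters is closure against 1,5-hydrogen shift or interception of the ketene, and it is secured by the alkene geometry from step 8 (side chain trans to the ring carbon, hence outward on the triene terminus) and by the neutral, nucleophile-free medium, which also leaves the silyl ether and both benzylic stereocentres untouched.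

Step 13
Reactants: 21 methyl 2-{(1S,2R)-1-[3,5-bis(benzyloxy)phenyl]-2-(tert-butyldimethylsilyloxy)-2-[3,4,5-tris(benzyloxy)phenyl]ethyl}-3-hydroxy-4,5-diisopropoxybenzoate
Product: 22 methyl (2S,3S)-3-[3,5-bis(benzyloxy)phenyl]-6,7-diisopropoxy-2-[3,4,5-tris(benzyloxy)phenyl]-2,3-dihydrobenzofuran-4-carboxylate
Conditions: TFA, CH2Cl2, −20 → 0 °C
Reagents that add atoms: none
Why: Acid-mediated SN1 cycloetherification: the benzylic silyl ether ionises to a cation stabilised by the para-benzyloxy group, the C7a phenol closes the five-membered ring in a 5-exo-trig sense, and the C3 aryl group steers the C2 aryl group to the opposite face (reversible ionisation also favours the trans ring), so C2 is set as S under control of C3, while the methyl ester is only a weak, reversible trap for the cation.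

Step 14
Reactants: 22 methyl (2S,3S)-3-[3,5-bis(benzyloxy)phenyl]-6,7-diisopropoxy-2-[3,4,5-tris(benzyloxy)phenyl]-2,3-dihydrobenzofuran-4-carboxylate
Product: 23 {(2S,3S)-3-[3,5-bis(benzyloxy)phenyl]-6,7-diisopropoxy-2-[3,4,5-tris(benzyloxy)phenyl]-2,3-dihydrobenzofuran-4-yl}methanol
Conditions: LiAlH4, THF, 0 °C
Reagents that add atoms: none
Why: Hydride reduction of the aryl ester to the benzylic alcohol; the ethers and both stereocentres are inert to it.

Step 15
Reactants: 23 {(2S,3S)-3-[3,5-bis(benzyloxy)phenyl]-6,7-diisopropoxy-2-[3,4,5-tris(benzyloxy)phenyl]-2,3-dihydrobenzofuran-4-yl}methanol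
Product: 24 (2S,3S)-3-[3,5-bis(benzyloxy)phenyl]-6,7-diisopropoxy-2-[3,4,5-tris(benzyloxy)phenyl]-2,3-dihydrobenzofuran-4-carbaldehyde
Conditions: MnO2, CH2Cl2, rt
Reagents that add atoms: none
Why: Chemoselective oxidation of the benzylic alcohol to the aldehyde with activated MnO2 under neutral conditions that leave the benzylic stereocentres untouched.

Step 16
Reactants: 25 3,5-bis(benzyloxy)benzyl bromide
Product: 26 diethyl [3,5-bis(benzyloxy)benzyl]phosphonate
Conditions: P(OEt)3, neat, 130 °C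
Reagents that add atoms: triethyl phosphite, CCOP(OCC)OCC
Why: Michaelis–Arbuzov reaction of a benzylic bromide with triethyl phosphite.

Step 17
Reactants: 24 (2S,3S)-3-[3,5-bis(benzyloxy)phenyl]-6,7-diisopropoxy-2-[3,4,5-tris(benzyloxy)phenyl]-2,3-dihydrobenzofuran-4-carbaldehyde; 26 diethyl [3,5-bis(benzyloxy)benzyl]phosphonate
Product: 28 (2S,3S)-3-[3,5-bis(benzyloxy)phenyl]-4-{(E)-2-[3,5-bis(benzyloxy)phenyl]ethenyl}-6,7-diisopropoxy-2-[3,4,5-tris(benzyloxy)phenyl]-2,3-dihydrobenzofuran, via potassium phosphonate carbanion 27 (not isolated)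
Conditions: KOtBu, THF, 0 °C → rt
Reagents that add atoms: none
Why: Horner–Wadsworth–Emmons olefination with a benzylic phosphonate, which should give the (E)-stilbene through the favoured anti elimination pathway; the aldehyde has no α-hydrogen and the benzylic stereocentres are not acidic enough to be affected.

Step 18
Reactants: 28 (2S,3S)-3-[3,5-bis(benzyloxy)phenyl]-4-{(E)-2-[3,5-bis(benzyloxy)phenyl]ethenyl}-6,7-diisopropoxy-2-[3,4,5-tris(benzyloxy)phenyl]-2,3-dihydrobenzofuran
Product: 29 Scirpusin C, 5-{(2S,3S)-3-(3,5-dihydroxyphenyl)-4-[(E)-2-(3,5-dihydroxyphenyl)ethenyl]-6,7-dihydroxy-2,3-dihydrobenzofuran-2-yl}benzene-1,2,3-triol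
Conditions: BCl3, C6HMe5, CH2Cl2, −78 → 0 °C; MeOH quench
Reagents that add atoms: none
Why: Lewis-acid ether cleavage with a cation scavenger: BCl3 should remove the seven benzyl groups at −78 °C (trapped by pentamethylbenzene) and the two isopropyl groups on brief warming, without HBr or elevated temperature, so the stilbene, the C2–O1 bond and both stereocentres should survive.

Compound list
1 | 2-[3,5-bis(benzyloxy)phenyl]acetic acid | OC(=O)Cc1cc(OCc2ccccc2)cc(OCc2ccccc2)c1 | starting material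
2 | (R)-4-benzyloxazolidin-2-one | O=C1N[C@H](Cc2ccccc2)CO1 | starting material
3 | 2-[3,5-bis(benzyloxy)phenyl]acetic pivalic anhydride | CC(C)(C)C(=O)OC(=O)Cc1cc(OCc2ccccc2)cc(OCc2ccccc2)c1 | intermediate, not isolated
4 | (R)-4-benzyl-3-{2-[3,5-bis(benzyloxy)phenyl]acetyl}oxazolidin-2-one | O=C(Cc1cc(OCc2ccccc2)cc(OCc2ccccc2)c1)N1[C@H](Cc2ccccc2)COC1=O | intermediate
5 | 3,4,5-tris(benzyloxy)benzaldehyde | O=Cc1cc(OCc2ccccc2)c(OCc2ccccc2)c(OCc2ccccc2)c1 | starting material
6 | dibutylboron (Z)-enolate of 4 | CCCCB(CCCC)O/C(N1[C@H](Cc2ccccc2)COC1=O)=C\c1cc(OCc2ccccc2)cc(OCc2ccccc2)c1 | intermediate, not isolated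
7 | (R)-4-benzyl-3-{(2R,3R)-2-[3,5-bis(benzyloxy)phenyl]-3-hydroxy-3-[3,4,5-tris(benzyloxy)phenyl]propanoyl}oxazolidin-2-one (syn aldol) | O=C(N1[C@H](Cc2ccccc2)COC1=O)[C@H](c1cc(OCc2ccccc2)cc(OCc2ccccc2)c1)[C@@H](O)c1cc(OCc2ccccc2)c(OCc2ccccc2)c(OCc2ccccc2)c1 | intermediate
8 | (R)-4-benzyl-3-{(2R,3R)-2-[3,5-bis(benzyloxy)phenyl]-3-(tert-butyldimethylsilyloxy)-3-[3,4,5-tris(benzyloxy)phenyl]propanoyl}oxazolidin-2-one | O=C(N1[C@H](Cc2ccccc2)COC1=O)[C@H](c1cc(OCc2ccccc2)cc(OCc2ccccc2)c1)[C@@H](O[Si](C)(C)C(C)(C)C)c1cc(OCc2ccccc2)c(OCc2ccccc2)c(OCc2ccccc2)c1 | intermediate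
9 | (2S,3R)-2-[3,5-bis(benzyloxy)phenyl]-3-(tert-butyldimethylsilyloxy)-3-[3,4,5-tris(benzyloxy)phenyl]propan-1-ol | OC[C@H](c1cc(OCc2ccccc2)cc(OCc2ccccc2)c1)[C@@H](O[Si](C)(C)C(C)(C)C)c1cc(OCc2ccccc2)c(OCc2ccccc2)c(OCc2ccccc2)c1 | intermediate
10 | (2R,3R)-2-[3,5-bis(benzyloxy)phenyl]-3-(tert-butyldimethylsilyloxy)-3-[3,4,5-tris(benzyloxy)phenyl]propanal | O=C[C@H](c1cc(OCc2ccccc2)cc(OCc2ccccc2)c1)[C@@H](O[Si](C)(C)C(C)(C)C)c1cc(OCc2ccccc2)c(OCc2ccccc2)c(OCc2ccccc2)c1 | intermediate
11 | (3R,4R)-3-[3,5-bis(benzyloxy)phenyl]-1,1-dibromo-4-(tert-butyldimethylsilyloxy)-4-[3,4,5-tris(benzyloxy)phenyl]but-1-ene | BrC(Br)=C[C@H](c1cc(OCc2ccccc2)cc(OCc2ccccc2)c1)[C@@H](O[Si](C)(C)C(C)(C)C)c1cc(OCc2ccccc2)c(OCc2ccccc2)c(OCc2ccccc2)c1 | intermediate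
12 | lithium (3S,4R)-3-[3,5-bis(benzyloxy)phenyl]-4-(tert-butyldimethylsilyloxy)-4-[3,4,5-tris(benzyloxy)phenyl]but-1-yn-1-ide | [Li]C#C[C@H](c1cc(OCc2ccccc2)cc(OCc2ccccc2)c1)[C@@H](O[Si](C)(C)C(C)(C)C)c1cc(OCc2ccccc2)c(OCc2ccccc2)c(OCc2ccccc2)c1 | intermediate, not isolated
13 | methyl (4S,5R)-4-[3,5-bis(benzyloxy)phenyl]-5-(tert-butyldimethylsilyloxy)-5-[3,4,5-tris(benzyloxy)phenyl]pent-2-ynoate | COC(=O)C#C[C@H](c1cc(OCc2ccccc2)cc(OCc2ccccc2)c1)[C@@H](O[Si](C)(C)C(C)(C)C)c1cc(OCc2ccccc2)c(OCc2ccccc2)c(OCc2ccccc2)c1 | intermediate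
14 | methyl (2E,4R,5R)-4-[3,5-bis(benzyloxy)phenyl]-5-(tert-butyldimethylsilyloxy)-2-(tributylstannyl)-5-[3,4,5-tris(benzyloxy)phenyl]pent-2-enoate | CCCC[Sn](CCCC)(CCCC)/C(C(=O)OC)=C/[C@H](c1cc(OCc2ccccc2)cc(OCc2ccccc2)c1)[C@@H](O[Si](C)(C)C(C)(C)C)c1cc(OCc2ccccc2)c(OCc2ccccc2)c(OCc2ccccc2)c1 | intermediate
15 | diisopropyl squarate (3,4-diisopropoxycyclobut-3-ene-1,2-dione) | CC(C)OC1=C(OC(C)C)C(=O)C1=O | starting material
16 | 4-hydroxy-2,3-diisopropoxycyclobut-2-en-1-one (racemic) | O=C1C(OC(C)C)=C(OC(C)C)C1O | intermediate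
17 | 4-chloro-2,3-diisopropoxycyclobut-2-en-1-one (racemic) | O=C1C(OC(C)C)=C(OC(C)C)C1Cl | intermediate
18 | methyl (2Z,4R,5R)-4-[3,5-bis(benzyloxy)phenyl]-5-(tert-butyldimethylsilyloxy)-2-(2,3-diisopropoxy-4-oxocyclobut-2-en-1-yl)-5-[3,4,5-tris(benzyloxy)phenyl]pent-2-enoate (both epimers at the ring carbon) | O=C1C(OC(C)C)=C(OC(C)C)C1/C(C(=O)OC)=C/[C@H](c1cc(OCc2ccccc2)cc(OCc2ccccc2)c1)[C@@H](O[Si](C)(C)C(C)(C)C)c1cc(OCc2ccccc2)c(OCc2ccccc2)c(OCc2ccccc2)c1 | intermediate
19 | dienylketene: methyl (2Z,4R,5R)-4-[3,5-bis(benzyloxy)phenyl]-5-(tert-butyldimethylsilyloxy)-2-[(1E)-2,3-diisopropoxy-4-oxobuta-1,3-dien-1-yl]-5-[3,4,5-tris(benzyloxy)phenyl]pent-2-enoate | O=C=C(OC(C)C)/C(OC(C)C)=C\C(C(=O)OC)=C\[C@H](c1cc(OCc2ccccc2)cc(OCc2ccccc2)c1)[C@@H](O[Si](C)(C)C(C)(C)C)c1cc(OCc2ccccc2)c(OCc2ccccc2)c(OCc2ccccc2)c1 | intermediate, not isolated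
20 | cyclohexadienone: methyl 3,4-diisopropoxy-5-oxocyclohexa-1,3-diene-1-carboxylate bearing at C6 the 1-[3,5-bis(benzyloxy)phenyl]-2-(tert-butyldimethylsilyloxy)-2-[3,4,5-tris(benzyloxy)phenyl]ethyl group (side-chain centres as in 18; C6 as a mixture) | O=C1C(OC(C)C)=C(OC(C)C)C=C(C(=O)OC)C1[C@H](c1cc(OCc2ccccc2)cc(OCc2ccccc2)c1)[C@@H](O[Si](C)(C)C(C)(C)C)c1cc(OCc2ccccc2)c(OCc2ccccc2)c(OCc2ccccc2)c1 | intermediate, not isolated
21 | methyl 2-{(1S,2R)-1-[3,5-bis(benzyloxy)phenyl]-2-(tert-butyldimethylsilyloxy)-2-[3,4,5-tris(benzyloxy)phenyl]ethyl}-3-hydroxy-4,5-diisopropoxybenzoate | COC(=O)c1cc(OC(C)C)c(OC(C)C)c(O)c1[C@H](c1cc(OCc2ccccc2)cc(OCc2ccccc2)c1)[C@@H](O[Si](C)(C)C(C)(C)C)c1cc(OCc2ccccc2)c(OCc2ccccc2)c(OCc2ccccc2)c1 | intermediate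
22 | methyl (2S,3S)-3-[3,5-bis(benzyloxy)phenyl]-6,7-diisopropoxy-2-[3,4,5-tris(benzyloxy)phenyl]-2,3-dihydrobenzofuran-4-carboxylate | COC(=O)c1cc(OC(C)C)c(OC(C)C)c2c1[C@H](c1cc(OCc3ccccc3)cc(OCc3ccccc3)c1)[C@@H](c1cc(OCc3ccccc3)c(OCc3ccccc3)c(OCc3ccccc3)c1)O2 | intermediate
23 | {(2S,3S)-3-[3,5-bis(benzyloxy)phenyl]-6,7-diisopropoxy-2-[3,4,5-tris(benzyloxy)phenyl]-2,3-dihydrobenzofuran-4-yl}methanol | OCc1cc(OC(C)C)c(OC(C)C)c2c1[C@H](c1cc(OCc3ccccc3)cc(OCc3ccccc3)c1)[C@@H](c1cc(OCc3ccccc3)c(OCc3ccccc3)c(OCc3ccccc3)c1)O2 | intermediate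
24 | (2S,3S)-3-[3,5-bis(benzyloxy)phenyl]-6,7-diisopropoxy-2-[3,4,5-tris(benzyloxy)phenyl]-2,3-dihydrobenzofuran-4-carbaldehyde | O=Cc1cc(OC(C)C)c(OC(C)C)c2c1[C@H](c1cc(OCc3ccccc3)cc(OCc3ccccc3)c1)[C@@H](c1cc(OCc3ccccc3)c(OCc3ccccc3)c(OCc3ccccc3)c1)O2 | intermediate
25 | 3,5-bis(benzyloxy)benzyl bromide | BrCc1cc(OCc2ccccc2)cc(OCc2ccccc2)c1 | starting material
26 | diethyl [3,5-bis(benzyloxy)benzyl]phosphonate | CCOP(=O)(Cc1cc(OCc2ccccc2)cc(OCc2ccccc2)c1)OCC | intermediate
27 | potassium salt of the benzylic carbanion of 26 | [K+].CCOP(=O)([CH-]c1cc(OCc2ccccc2)cc(OCc2ccccc2)c1)OCC | intermediate, not isolated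
28 | (2S,3S)-3-[3,5-bis(benzyloxy)phenyl]-4-{(E)-2-[3,5-bis(benzyloxy)phenyl]ethenyl}-6,7-diisopropoxy-2-[3,4,5-tris(benzyloxy)phenyl]-2,3-dihydrobenzofuran | C(=C/c1cc(OC(C)C)c(OC(C)C)c2c1[C@H](c1cc(OCc3ccccc3)cc(OCc3ccccc3)c1)[C@@H](c1cc(OCc3ccccc3)c(OCc3ccccc3)c(OCc3ccccc3)c1)O2)\c1cc(OCc2ccccc2)cc(OCc2ccccc2)c1 | intermediate
29 | Scirpusin C, 5-{(2S,3S)-3-(3,5-dihydroxyphenyl)-4-[(E)-2-(3,5-dihydroxyphenyl)ethenyl]-6,7-dihydroxy-2,3-dihydrobenzofuran-2-yl}benzene-1,2,3-triol | Oc1cc(O)cc(/C=C/c2cc(O)c(O)c3c2[C@H](c2cc(O)cc(O)c2)[C@@H](c2cc(O)c(O)c(O)c2)O3)c1 | target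

Total step count: 18.
Longest linear sequence: 15 steps (steps 1–8, 11–15, 17, 18); steps 9–10 and step 16 are side branches.

Steps most likely to fail

Step 11 is the most exposed. Transfer of the hindered, ester-bearing alkenyl group from tin to palladium may be slow, so that the ionisable chloride 17 is lost by hydrolysis or dealkylation and the stannane by protodestannylation before the coupling takes place. The fallback leaves the chloride out and uses ionisation of an allylic ester instead of oxidative addition to a halide. Setting out from 16, acetylation (Ac2O, pyridine, DMAP, CH2Cl2, 0 °C) should give the bench-stable 2,3-diisopropoxy-4-oxocyclobut-2-en-1-yl acetate F1. Zerovalent palladium should ionise this in the Tsuji–Trost manner, and coupling of F1 with 14 (Pd2(dba)3, LiCl, DMF, 25–40 °C) would rejoin the route at 18.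

Step 13 comes second. The benzylic cation may be captured by the neighbouring ester oxygen (lactone formation) or lose the C3 proton (triarylalkene, loss of the stereocentre) faster than the phenol closes the ring. The fallback replaces ionisation by displacement. Setting out from 21, buffered desilylation (HF·pyridine, pyridine, THF, 0 °C) should give methyl 2-{(1S,2R)-1-[3,5-bis(benzyloxy)phenyl]-2-hydroxy-2-[3,4,5-tris(benzyloxy)phenyl]ethyl}-3-hydroxy-4,5-diisopropoxybenzoate F2. Mitsunobu cyclodehydration of F2 (PPh3, DIAD, THF, 0 °C) should close O1–C2 with inversion, which from the syn carbinol gives the 2,3-trans ester, so the route is rejoined at 22.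

Step 7 comes third. Butyllithium or the lithium acetylide may remove the doubly activated proton at the arylmethine carbon (propargyl–allenyl isomerisation), eroding the configuration of the future C3. The fallback reaches the stannane without any acetylide. Setting out from 10, olefination with methyl 2-bromo-2-[bis(2,2,2-trifluoroethoxy)phosphoryl]acetate (KOtBu, 18-crown-6, THF, −78 °C; a Still–Gennari-type reagent that places the side chain cis to the ester) should give methyl (2E,4R,5R)-4-[3,5-bis(benzyloxy)phenyl]-2-bromo-5-(tert-butyldimethylsilyloxy)-5-[3,4,5-tris(benzyloxy)phenyl]pent-2-enoate F3. Palladium-catalysed stannylation of F3 with hexabutylditin (Pd(PPh3)4, toluene, 80 °C) would rejoin the route at 14.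

Further compounds
F1 | step 11 | 2,3-diisopropoxy-4-oxocyclobut-2-en-1-yl acetate | CC(=O)OC1C(OC(C)C)=C(OC(C)C)C1=O
F2 | step 13 | methyl 2-{(1S,2R)-1-[3,5-bis(benzyloxy)phenyl]-2-hydroxy-2-[3,4,5-tris(benzyloxy)phenyl]ethyl}-3-hydroxy-4,5-diisopropoxybenzoate | COC(=O)c1cc(OC(C)C)c(OC(C)C)c(O)c1[C@H](c1cc(OCc2ccccc2)cc(OCc2ccccc2)c1)[C@@H](O)c1cc(OCc2ccccc2)c(OCc2ccccc2)c(OCc2ccccc2)c1
F3 | step 7 | methyl (2E,4R,5R)-4-[3,5-bis(benzyloxy)phenyl]-2-bromo-5-(tert-butyldimethylsilyloxy)-5-[3,4,5-tris(benzyloxy)phenyl]pent-2-enoate | Br/C(C(=O)OC)=C/[C@H](c1cc(OCc2ccccc2)cc(OCc2ccccc2)c1)[C@@H](O[Si](C)(C)C(C)(C)C)c1cc(OCc2ccccc2)c(OCc2ccccc2)c(OCc2ccccc2)c1
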